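**Retrosynthetic overview**
- The hydroxytyrosol ester is cut first (Steglich C–O), giving the pyran-4-acetic acid and 3,4-bis-O-TBS hydroxytyrosol; the acid arm comes from a PMB-protected 2-hydroxyethyl arm, and C3–CH2OH from a C3 carboxyl.
- The strategy rests on this feature: ring atoms O1–C2(CH3)–C3 plus the exocyclic carbon on C3 are (R)-3-hydroxybutanoic acid, and C6–C5(CO2Me)–C4 with its arm are an (E)-2-formyl enoate. The 3,4-dihydro-2H-pyran ring (O1, C2, C3, C4, C5, C6) is therefore the [3,3] isomer of the cyclic acylal (1,3-dioxan-4-one) of these two pieces.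
- Key disconnection: C3–C4, by Ireland–Claisen rearrangement of the silyl ketene acetal of the cis-2-alkenyl-6-methyl-1,3-dioxan-4-one; the same event sets C3 and C4 and makes C5=C6 the enol ether.
- The dioxanone comes from bis-silylated (R)-3-hydroxybutanoic acid and the formyl enoate, which comes from the Baylis–Hillman adduct of methyl acrylate and 3-(PMB-oxy)propanal through the transposed allylic bromide.
- Ring order: the dioxanone is made first (acetalisation) and is exchanged for the dihydropyran in the key step; the arene arrives with hydroxytyrosol.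

Key step: step 9

Assumption: the target SMILES is read as the (2R,3R,4S) isomer (2-CH3/3-CH2OH trans, 3-CH2OH/4-arm trans); pyran atoms are numbered O1, C2 (CH3), C3 (CH2OH), C4 (arm), C5 (CO2Me), C6 (enol-ether CH) throughout.

**Step 1**
Reactants: 1 propane-1,3-diol
Product: 2 3-[(4-methoxybenzyl)oxy]propan-1-ol
Conditions: NaH (1 equiv), diol in excess, PMBCl, Bu4NI (cat.), THF/DMF, 0 °C → rt
Reagents that add atoms: 4-methoxybenzyl chloride, COc1ccc(CCl)cc1
Why: Williamson etherification of the mono-alkoxide, with excess diol used so that the mono-ether should dominate.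

**Step 2**
Reactants: 2 3-[(4-methoxybenzyl)oxy]propan-1-ol
Product: 3 3-[(4-methoxybenzyl)oxy]propanal
Conditions: TEMPO (cat.), PhI(OAc)2, CH2Cl2, rt
Reagents that add atoms: none
Why: Oxoammonium (TEMPO/BAIB) oxidation stops at the aldehyde in dry CH2Cl2 and is non-basic, so the β-alkoxy aldehyde should not eliminate.

**Step 3**
Reactants: 3 3-[(4-methoxybenzyl)oxy]propanal; 4 methyl acrylate
Product: 5 methyl 3-hydroxy-5-[(4-methoxybenzyl)oxy]-2-methylidenepentanoate (racemic)
Conditions: DABCO, methyl acrylate in excess, MeOH (few equiv), rt, several days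
Reagents that add atoms: none
Why: Morita–Baylis–Hillman reaction of an unhindered aliphatic aldehyde; the carbinol centre is racemic and is erased in step 4.

**Step 4**
Reactants: 5 methyl 3-hydroxy-5-[(4-methoxybenzyl)oxy]-2-methylidenepentanoate
Product: 6 methyl (2Z)-2-(bromomethyl)-5-[(4-methoxybenzyl)oxy]pent-2-enoate
Conditions: NBS, Me2S, CH2Cl2, 0 °C → rt
Reagents that add atoms: N-bromosuccinimide, O=C1CCC(=O)N1Br
Why: Corey–Kim-type activation of the allylic alcohol followed by SN2′ attack of bromide should give the conjugated, transposed bromide with the side arm cis to CH2Br (trans to the ester), which fixes the alkene geometry needed later.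

**Step 5**
Reactants: 6 methyl (2Z)-2-(bromomethyl)-5-[(4-methoxybenzyl)oxy]pent-2-enoate
Product: 7 methyl (2E)-2-formyl-5-[(4-methoxybenzyl)oxy]pent-2-enoate
Conditions: NMO (excess), 4 Å MS, MeCN, 0 °C → rt; used without storage
Reagents that add atoms: N-methylmorpholine N-oxide, C[N+]1([O-])CCOCC1
Why: Kornblum-type oxidation of a primary allylic bromide with an amine N-oxide (SN2 O-alkylation, then loss of the amine) should give the aldehyde with the alkene geometry retained (Z becomes E only by CIP priority; the arm stays cis to the formyl carbon).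

**Step 6**
Reactants: 8 methyl (R)-3-hydroxybutanoate
Product: 9 (R)-3-hydroxybutanoic acid
Conditions: KOH, H2O/MeOH, 0 °C → rt; then HCl to pH 2, continuous extraction
Reagents that add atoms: potassium hydroxide, [K+].[OH-]
Why: Ester saponification at or below room temperature, conditions under which the β-hydroxy acid should neither eliminate nor racemise.

**Step 7**
Reactants: 9 (R)-3-hydroxybutanoic acid
Product: 10 trimethylsilyl (R)-3-[(trimethylsilyl)oxy]butanoate
Conditions: TMSCl, Et3N, CH2Cl2, 0 °C → rt; filtration, distillation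
Reagents that add atoms: chlorotrimethylsilane, C[Si](C)(C)Cl
Why: Exhaustive O-silylation of hydroxyl and carboxyl gives the bis-silyl donor needed for acetalisation without free water.

**Step 8**
Reactants: 7 methyl (2E)-2-formyl-5-[(4-methoxybenzyl)oxy]pent-2-enoate; 10 trimethylsilyl (R)-3-[(trimethylsilyl)oxy]butanoate
Product: 11 methyl (2E)-5-[(4-methoxybenzyl)oxy]-2-[(2R,4R)-4-methyl-6-oxo-1,3-dioxan-2-yl]pent-2-enoate (the cis-2-alkenyl-6-methyl-1,3-dioxan-4-one)
Conditions: TMSOTf (cat.), CH2Cl2, −78 °C; pyridine quench; chromatography to remove any trans isomer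
Reagents that add atoms: none
Why: Noyori-type silyl-transfer acetalisation is the standard route to 2-substituted 6-methyl-1,3-dioxan-4-ones, and the new acetal centre should form cis to the methyl group (both substituents equatorial on closure), controlled by the hydroxybutanoate stereocentre.

**Step 9**
Reactants: 11 methyl (2E)-5-[(4-methoxybenzyl)oxy]-2-[(2R,4R)-4-methyl-6-oxo-1,3-dioxan-2-yl]pent-2-enoate
Product: 14 (2R,3S,4S)-5-(methoxycarbonyl)-4-{2-[(4-methoxybenzyl)oxy]ethyl}-2-methyl-3,4-dihydro-2H-pyran-3-carboxylic acid, via silyl ketene acetal 12 (not isolated), via trimethylsilyl ester 13 (not isolated)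
Conditions: TMSCl, Et3N, then LiHMDS, THF, −78 °C; warm to rt, then PhMe, 65 °C; 5% aq. citric acid
Reagents that add atoms: none
Why: Proposed new method: LiHMDS should remove an α-proton of the acylal lactone in the presence of TMSCl, so that the enolate is silylated before it can β-eliminate, and the endocyclic silyl ketene acetal 12 then holds the 1,5-diene (ketene acetal C=C, acyl oxygen, acetal carbon, enoate C=C) that rearranges [3,3], forming C3–C4, breaking the acyl-oxygen–C6 bond and moving the alkene to C5=C6. The closest known reaction is the Ireland–Claisen rearrangement of 6-alkenyl-1,4-dioxan-2-ones to dihydropyrans, which also has to pass through a boat because the ketene acetal is endocyclic; here the bond that breaks is an acetal C–O bond, which should lower the barrier. The dihydropyran closes through the sigmatropic C–C bond formation itself, in a bicyclo[2.2.2]-type transition state made of the six pericyclic atoms and the O1–C2 bridge, so the dioxanone is exchanged for the pyran in one event and no separate cyclisation is needed. C3 is set because the alkenyl group can reach the ketene acetal carbon only on the ring face it occupies, cis to the methyl group of 11, which places the new carboxyl trans to the C2 methyl, the opposite sense to intermolecular alkylation of 3-hydroxybutanoate enolates. C4 is set by the E alkene: in the enforced boat the arm sits on the inner position, so it ends trans to the carboxyl and cis to the methyl. The step needs α-deprotonation of the lactone in preference to γ-deprotonation of the enoate, which the higher acidity of the acylal lactone and the internal quench should secure, and it must pay for a syn-axial methyl/arm contact in the boat, which should slow it (hence the warming) without opening a second diastereomeric channel.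

**Step 10**
Reactants: 14 (2R,3S,4S)-5-(methoxycarbonyl)-4-{2-[(4-methoxybenzyl)oxy]ethyl}-2-methyl-3,4-dihydro-2H-pyran-3-carboxylic acid
Product: 15 methyl (2R,3R,4S)-3-(hydroxymethyl)-4-{2-[(4-methoxybenzyl)oxy]ethyl}-2-methyl-3,4-dihydro-2H-pyran-5-carboxylate
Conditions: BH3·THF, THF, −10 → 0 °C; then H2O
Reagents that add atoms: none
Why: Borane reduces a carboxylic acid through its acyloxyborane much faster than it touches an ester or the electron-poor β-alkoxyacrylate alkene, so only the C3 carboxyl should be reduced.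

**Step 11**
Reactants: 15 methyl (2R,3R,4S)-3-(hydroxymethyl)-4-{2-[(4-methoxybenzyl)oxy]ethyl}-2-methyl-3,4-dihydro-2H-pyran-5-carboxylate
Product: 16 methyl (2R,3R,4S)-3-{[(tert-butyldimethylsilyl)oxy]methyl}-4-{2-[(4-methoxybenzyl)oxy]ethyl}-2-methyl-3,4-dihydro-2H-pyran-5-carboxylate
Conditions: TBSCl, imidazole, DMF, rt
Reagents that add atoms: tert-butyldimethylsilyl chloride, CC(C)(C)[Si](C)(C)Cl
Why: Standard silylation of the primary alcohol, which keeps it from lactonising onto the arm once that is oxidised.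

**Step 12**
Reactants: 16 methyl (2R,3R,4S)-3-{[(tert-butyldimethylsilyl)oxy]methyl}-4-{2-[(4-methoxybenzyl)oxy]ethyl}-2-methyl-3,4-dihydro-2H-pyran-5-carboxylate
Product: 17 methyl (2R,3R,4S)-3-{[(tert-butyldimethylsilyl)oxy]methyl}-4-(2-hydroxyethyl)-2-methyl-3,4-dihydro-2H-pyran-5-carboxylate
Conditions: DDQ, CH2Cl2/pH 7 buffer, 0 °C → rt; carried on at once
Reagents that add atoms: none
Why: Oxidative PMB cleavage with DDQ is neutral and should spare the TBS ether and the electron-poor enol ether; the alcohol is used at once because base could close it onto the C5 ester.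

**Step 13**
Reactants: 17 methyl (2R,3R,4S)-3-{[(tert-butyldimethylsilyl)oxy]methyl}-4-(2-hydroxyethyl)-2-methyl-3,4-dihydro-2H-pyran-5-carboxylate
Product: 19 2-[(2R,3R,4S)-3-{[(tert-butyldimethylsilyl)oxy]methyl}-5-(methoxycarbonyl)-2-methyl-3,4-dihydro-2H-pyran-4-yl]acetic acid, via aldehyde 18 (not isolated)
Conditions: TEMPO (cat.), PhI(OAc)2 (2.5 equiv), MeCN/H2O, rt
Reagents that add atoms: water, O
Why: TEMPO/BAIB oxidation in aqueous acetonitrile takes a primary alcohol through the aldehyde hydrate to the acid under mildly acidic conditions that the TBS ether and the vinylogous carbonate should tolerate.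

**Step 14**
Reactants: 20 hydroxytyrosol
Product: 21 tert-butyl{2-[3,4-bis(tert-butyldimethylsilyloxy)phenyl]ethoxy}dimethylsilane
Conditions: TBSCl (excess), imidazole, DMF, rt
Reagents that add atoms: tert-butyldimethylsilyl chloride, CC(C)(C)[Si](C)(C)Cl
Why: Exhaustive silylation of the two phenols and the primary alcohol.

**Step 15**
Reactants: 21 tert-butyl{2-[3,4-bis(tert-butyldimethylsilyloxy)phenyl]ethoxy}dimethylsilane
Product: 22 2-[3,4-bis(tert-butyldimethylsilyloxy)phenyl]ethanol
Conditions: CSA (cat.), MeOH/CH2Cl2, 0 °C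
Reagents that add atoms: none
Why: Acid-catalysed methanolysis cleaves a primary alkyl TBS ether much faster than aryl TBS ethers, so only the aliphatic hydroxyl should be released.

**Step 16**
Reactants: 19 2-[(2R,3R,4S)-3-{[(tert-butyldimethylsilyl)oxy]methyl}-5-(methoxycarbonyl)-2-methyl-3,4-dihydro-2H-pyran-4-yl]acetic acid; 22 2-[3,4-bis(tert-butyldimethylsilyloxy)phenyl]ethanol
Product: 23 methyl (2R,3R,4S)-4-(2-{2-[3,4-bis(tert-butyldimethylsilyloxy)phenyl]ethoxy}-2-oxoethyl)-3-{[(tert-butyldimethylsilyl)oxy]methyl}-2-methyl-3,4-dihydro-2H-pyran-5-carboxylate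
Conditions: DCC, DMAP (cat.), CH2Cl2, 0 °C → rt
Reagents that add atoms: none
Why: Steglich esterification of an unhindered acetic acid arm with a primary alcohol; no stereocentre is α to the activated carboxyl.

**Step 17**
Reactants: 23 methyl (2R,3R,4S)-4-(2-{2-[3,4-bis(tert-butyldimethylsilyloxy)phenyl]ethoxy}-2-oxoethyl)-3-{[(tert-butyldimethylsilyl)oxy]methyl}-2-methyl-3,4-dihydro-2H-pyran-5-carboxylate
Product: 24 methyl (2R,3R,4S)-4-{2-[2-(3,4-dihydroxyphenyl)ethoxy]-2-oxoethyl}-3-(hydroxymethyl)-2-methyl-3,4-dihydro-2H-pyran-5-carboxylate (target)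
Conditions: HF·pyridine, pyridine, THF, 0 °C → rt
Reagents that add atoms: none
Why: Buffered HF desilylation removes the two aryl and the one alkyl TBS ether without base, so the freed CH2OH should not transesterify onto the arm ester and the catechol should not be oxidised.

**Compound list**
1 | propane-1,3-diol | OCCCO | starting material
2 | 3-[(4-methoxybenzyl)oxy]propan-1-ol | OCCCOCc1ccc(OC)cc1 | intermediate
3 | 3-[(4-methoxybenzyl)oxy]propanal | O=CCCOCc1ccc(OC)cc1 | intermediate
4 | methyl acrylate | C=CC(=O)OC | starting material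
5 | methyl 3-hydroxy-5-[(4-methoxybenzyl)oxy]-2-methylidenepentanoate (racemic) | C=C(C(=O)OC)C(O)CCOCc1ccc(OC)cc1 | intermediate
6 | methyl (2Z)-2-(bromomethyl)-5-[(4-methoxybenzyl)oxy]pent-2-enoate | COC(=O)/C(CBr)=C/CCOCc1ccc(OC)cc1 | intermediate
7 | methyl (2E)-2-formyl-5-[(4-methoxybenzyl)oxy]pent-2-enoate | COC(=O)/C(C=O)=C/CCOCc1ccc(OC)cc1 | intermediate
8 | methyl (R)-3-hydroxybutanoate | C[C@@H](O)CC(=O)OC | starting material
9 | (R)-3-hydroxybutanoic acid | C[C@@H](O)CC(=O)O | intermediate
10 | trimethylsilyl (R)-3-[(trimethylsilyl)oxy]butanoate | C[C@@H](O[Si](C)(C)C)CC(=O)O[Si](C)(C)C | intermediate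
11 | methyl (2E)-5-[(4-methoxybenzyl)oxy]-2-[(2R,4R)-4-methyl-6-oxo-1,3-dioxan-2-yl]pent-2-enoate (cis-dioxanone) | O1[C@H](C)CC(=O)O[C@@H]1/C(C(=O)OC)=C\CCOCc2ccc(OC)cc2 | intermediate
12 | methyl (2E)-5-[(4-methoxybenzyl)oxy]-2-[(2R,4R)-4-methyl-6-[(trimethylsilyl)oxy]-4H-1,3-dioxin-2-yl]pent-2-enoate (silyl ketene acetal of 11) | O1[C@H](C)C=C(O[Si](C)(C)C)O[C@@H]1/C(C(=O)OC)=C\CCOCc2ccc(OC)cc2 | intermediate
13 | 5-methyl 3-trimethylsilyl (2R,3S,4S)-4-{2-[(4-methoxybenzyl)oxy]ethyl}-2-methyl-3,4-dihydro-2H-pyran-3,5-dicarboxylate | COC(=O)C1=CO[C@H](C)[C@@H](C(=O)O[Si](C)(C)C)[C@@H]1CCOCc2ccc(OC)cc2 | intermediate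
14 | (2R,3S,4S)-5-(methoxycarbonyl)-4-{2-[(4-methoxybenzyl)oxy]ethyl}-2-methyl-3,4-dihydro-2H-pyran-3-carboxylic acid | COC(=O)C1=CO[C@H](C)[C@@H](C(=O)O)[C@@H]1CCOCc2ccc(OC)cc2 | intermediate
15 | methyl (2R,3R,4S)-3-(hydroxymethyl)-4-{2-[(4-methoxybenzyl)oxy]ethyl}-2-methyl-3,4-dihydro-2H-pyran-5-carboxylate | COC(=O)C1=CO[C@H](C)[C@@H](CO)[C@@H]1CCOCc2ccc(OC)cc2 | intermediate
16 | methyl (2R,3R,4S)-3-{[(tert-butyldimethylsilyl)oxy]methyl}-4-{2-[(4-methoxybenzyl)oxy]ethyl}-2-methyl-3,4-dihydro-2H-pyran-5-carboxylate | COC(=O)C1=CO[C@H](C)[C@@H](CO[Si](C)(C)C(C)(C)C)[C@@H]1CCOCc2ccc(OC)cc2 | intermediate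
17 | methyl (2R,3R,4S)-3-{[(tert-butyldimethylsilyl)oxy]methyl}-4-(2-hydroxyethyl)-2-methyl-3,4-dihydro-2H-pyran-5-carboxylate | COC(=O)C1=CO[C@H](C)[C@@H](CO[Si](C)(C)C(C)(C)C)[C@@H]1CCO | intermediate
18 | methyl (2R,3R,4S)-3-{[(tert-butyldimethylsilyl)oxy]methyl}-2-methyl-4-(2-oxoethyl)-3,4-dihydro-2H-pyran-5-carboxylate | COC(=O)C1=CO[C@H](C)[C@@H](CO[Si](C)(C)C(C)(C)C)[C@@H]1CC=O | intermediate
19 | 2-[(2R,3R,4S)-3-{[(tert-butyldimethylsilyl)oxy]methyl}-5-(methoxycarbonyl)-2-methyl-3,4-dihydro-2H-pyran-4-yl]acetic acid | COC(=O)C1=CO[C@H](C)[C@@H](CO[Si](C)(C)C(C)(C)C)[C@@H]1CC(=O)O | intermediate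
20 | hydroxytyrosol | OCCc1ccc(O)c(O)c1 | starting material
21 | tert-butyl{2-[3,4-bis(tert-butyldimethylsilyloxy)phenyl]ethoxy}dimethylsilane | CC(C)(C)[Si](C)(C)OCCc1ccc(O[Si](C)(C)C(C)(C)C)c(O[Si](C)(C)C(C)(C)C)c1 | intermediate
22 | 2-[3,4-bis(tert-butyldimethylsilyloxy)phenyl]ethanol | OCCc1ccc(O[Si](C)(C)C(C)(C)C)c(O[Si](C)(C)C(C)(C)C)c1 | intermediate
23 | methyl (2R,3R,4S)-4-(2-{2-[3,4-bis(tert-butyldimethylsilyloxy)phenyl]ethoxy}-2-oxoethyl)-3-{[(tert-butyldimethylsilyl)oxy]methyl}-2-methyl-3,4-dihydro-2H-pyran-5-carboxylate | COC(=O)C1=CO[C@H](C)[C@@H](CO[Si](C)(C)C(C)(C)C)[C@@H]1CC(=O)OCCc2ccc(O[Si](C)(C)C(C)(C)C)c(O[Si](C)(C)C(C)(C)C)c2 | intermediate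
24 | methyl (2R,3R,4S)-4-{2-[2-(3,4-dihydroxyphenyl)ethoxy]-2-oxoethyl}-3-(hydroxymethyl)-2-methyl-3,4-dihydro-2H-pyran-5-carboxylate | COC(=O)C1=CO[C@H](C)[C@@H](CO)[C@@H]1CC(=O)OCCc1ccc(O)c(O)c1 | target

**Step count**
Total: 17 steps. Longest linear sequence: 13 steps (1–5, 8–13, 16, 17).

**Steps most likely to fail**

1. Step 9 (Proposed new method). The enolisation may go to the wrong site (γ-deprotonation of the enoate), the enolate or ketene acetal may fragment by β-elimination or retro-[4+2], or the rearrangement may stall because of the syn-axial methyl/arm contact in the boat. The fallback uses known enolate and lactone chemistry, sets out from 8 and comes back at 17.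
   - Fráter–Seebach hydroxymethylation of the dianion of 8 (LDA, then monomeric formaldehyde) should give the anti product methyl (2R,3R)-3-hydroxy-2-(hydroxymethyl)butanoate F1. Because the ester carbon becomes ring carbon C4 here, anti corresponds to the 2,3-trans pyran.
   - Selective silylation of the primary hydroxyl would give TBS ether F2, and capping of the secondary hydroxyl the TES ether F3.
   - DIBAL-H at −78 °C would give aldehyde F4, and Still–Gennari olefination the (Z)-enoate F5.
   - PPTS in methanol (TES removal and lactonisation) would give the trans-5,6-disubstituted 5,6-dihydro-2H-pyran-2-one F6.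
   - Copper-mediated conjugate addition of vinylmagnesium bromide, anti to the adjacent silyloxymethyl group, should give the 4-vinyl lactone F7.
   - α-Formylation (LDA, ethyl formate) would give the hydroxymethylidene lactone F8, and acidic methanol the Korte rearrangement to the dihydropyran ester F9, with loss of the TBS group.
   - Re-silylation to the TBS ether F10 and 9-BBN hydroboration–oxidation of the vinyl group would deliver alcohol 17, bypassing the PMB steps.

2. Step 8. The doubly activated enal may oligomerise or undergo oxa-conjugate addition under silyl triflate catalysis, and cis selectivity at the acetal carbon may be incomplete. The fallback sets out from 7 (with acid 9) and comes back at 11. Aldehyde 7 would first be masked (trimethyl orthoformate, PPTS, MeOH) as the dimethyl acetal F11. Acid-catalysed transacetalisation of F11 with the free hydroxy acid 9 (CSA, PhMe, 5 Å MS to take up methanol) should then give 11 under equilibrium control, where the cis isomer with both substituents equatorial is favoured.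

3. Step 5. The N-oxide may attack SN2′, or the amine formed may isomerise the alkene or deconjugate the formyl enoate as it forms. The fallback sets out from 6 and comes back at 7. Direct SN2 displacement of the bromide with potassium acetate (DMF) should give the (E)-allylic acetate F12 with the geometry retained. Methanolysis (K2CO3, MeOH, 0 °C) would give the (E)-allylic alcohol F13, and neutral MnO2 oxidation (CH2Cl2) the aldehyde 7.

**Further compounds**
F1 | step 9 | methyl (2R,3R)-3-hydroxy-2-(hydroxymethyl)butanoate | O[C@H](C)[C@@H](CO)C(=O)OC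
F2 | step 9 | methyl (2R,3R)-2-{[(tert-butyldimethylsilyl)oxy]methyl}-3-hydroxybutanoate | O[C@H](C)[C@@H](CO[Si](C)(C)C(C)(C)C)C(=O)OC
F3 | step 9 | methyl (2R,3R)-2-{[(tert-butyldimethylsilyl)oxy]methyl}-3-[(triethylsilyl)oxy]butanoate | CC[Si](CC)(CC)O[C@H](C)[C@@H](CO[Si](C)(C)C(C)(C)C)C(=O)OC
F4 | step 9 | (2R,3R)-2-{[(tert-butyldimethylsilyl)oxy]methyl}-3-[(triethylsilyl)oxy]butanal | CC[Si](CC)(CC)O[C@H](C)[C@@H](CO[Si](C)(C)C(C)(C)C)C=O
F5 | step 9 | methyl (2Z,4R,5R)-4-{[(tert-butyldimethylsilyl)oxy]methyl}-5-[(triethylsilyl)oxy]hex-2-enoate | CC[Si](CC)(CC)O[C@H](C)[C@@H](CO[Si](C)(C)C(C)(C)C)/C=C\C(=O)OC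
F6 | step 9 | (5R,6R)-5-{[(tert-butyldimethylsilyl)oxy]methyl}-6-methyl-5,6-dihydro-2H-pyran-2-one | O1[C@H](C)[C@@H](CO[Si](C)(C)C(C)(C)C)C=CC1=O
F7 | step 9 | (4S,5R,6R)-5-{[(tert-butyldimethylsilyl)oxy]methyl}-4-ethenyl-6-methyltetrahydro-2H-pyran-2-one (4,5-trans, 5,6-trans) | O1[C@H](C)[C@@H](CO[Si](C)(C)C(C)(C)C)[C@H](C=C)CC1=O
F8 | step 9 | 3-(hydroxymethylidene) derivative of F7 (α-formyl lactone, enol form; ring stereocentres as in F7) | O1[C@H](C)[C@@H](CO[Si](C)(C)C(C)(C)C)[C@H](C=C)C(=CO)C1=O
F9 | step 9 | methyl (2R,3R,4S)-4-ethenyl-3-(hydroxymethyl)-2-methyl-3,4-dihydro-2H-pyran-5-carboxylate | COC(=O)C1=CO[C@H](C)[C@@H](CO)[C@@H]1C=C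
F10 | step 9 | methyl (2R,3R,4S)-3-{[(tert-butyldimethylsilyl)oxy]methyl}-4-ethenyl-2-methyl-3,4-dihydro-2H-pyran-5-carboxylate | COC(=O)C1=CO[C@H](C)[C@@H](CO[Si](C)(C)C(C)(C)C)[C@@H]1C=C
F11 | step 8 | methyl (2E)-2-(dimethoxymethyl)-5-[(4-methoxybenzyl)oxy]pent-2-enoate | COC(=O)/C(C(OC)OC)=C/CCOCc1ccc(OC)cc1
F12 | step 5 | methyl (2E)-2-(acetoxymethyl)-5-[(4-methoxybenzyl)oxy]pent-2-enoate | COC(=O)/C(COC(C)=O)=C/CCOCc1ccc(OC)cc1
F13 | step 5 | methyl (2E)-2-(hydroxymethyl)-5-[(4-methoxybenzyl)oxy]pent-2-enoate | COC(=O)/C(CO)=C/CCOCc1ccc(OC)cc1
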